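## Retrosynthetic overview
1. The target comes from acidic removal of six MOM groups from the protected (2R,3R)-dihydroflavonol. Its pyranone ring (O1–C2, the last ring formed) is closed by a freed 2'-phenol opening an (αR,βS)-epoxychalcone with inversion.
2. The epoxide comes from an (E)-enone. The enone is cut at the future C2–C3 bond by a Claisen–Schmidt aldol condensation of a cyclohexenyl-benzaldehyde with 2-allyloxy-4-MOMO-acetophenone. This is the key fragment union.
3. The cyclohexenyl-benzaldehyde (first ring formed) comes from an exo-selective, VANOL/boron-controlled Diels–Alder reaction of tri-O-MOM morachalcone A with an (E)-dienyl-benzaldehyde.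
4. The chalcone comes from a second Claisen–Schmidt condensation, with the 3-prenyl ketone made by O-allylation, Claisen rearrangement and cross-metathesis. The diene comes from a Suzuki coupling of 5-bromosalicylaldehyde MOM ether with a dienyl boronate.
5. Ring order: cyclohexene, then oxirane, then dihydropyranone.

Shorthand:
- MOM = CH2OCH3.
- prenyl = 3-methylbut-2-en-1-yl.
- "core" = (1R,5S,6R)-5-[2,4-bis(MOMO)phenyl]-6-[2,4-bis(MOMO)-3-prenylbenzoyl]-3-methylcyclohex-2-en-1-yl, with the three ring substituents mutually trans.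

Assumption: (S)-VANOL is taken as the ligand antipode that gives the (1R,5S,6R) series. The sense is checked on the first batch, and (R)-VANOL is used instead if it proves opposite.

## Route

Step 1
Reactants: 1 2,4-dihydroxyacetophenone
Product: 2 4-(allyloxy)-2-hydroxyacetophenone
Conditions: allyl bromide (1.05 equiv), K2CO3, acetone, reflux
Reagents that add atoms: allyl bromide C=CCBr
Why: Williamson ether synthesis in which only the 4-OH reacts, because the 2-OH is hydrogen-bonded to the acetyl carbonyl.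

Step 2
Reactants: 2 4-(allyloxy)-2-hydroxyacetophenone
Product: 4 3-allyl-2,4-dihydroxyacetophenone, via ortho-dienone 3 (not isolated)
Conditions: N,N-diethylaniline, 200 °C
Reagents that add atoms: none
Why: Aromatic Claisen rearrangement followed by tautomerisation, in which chelation-induced bond fixation sends the allyl group to C3 between the two oxygens (the classical outcome for this substrate).

Step 3
Reactants: 4 3-allyl-2,4-dihydroxyacetophenone
Product: 5 3-allyl-2-hydroxy-4-(methoxymethoxy)acetophenone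
Conditions: MOMCl (1.1 equiv), K2CO3, acetone, rt
Reagents that add atoms: chloromethyl methyl ether COCCl
Why: Selective O-alkylation of the non-chelated 4-OH, which leaves free the 2-OH that the boron Lewis acid must bind later.

Step 4
Reactants: 5 3-allyl-2-hydroxy-4-(methoxymethoxy)acetophenone
Product: 6 2-hydroxy-4-(methoxymethoxy)-3-prenylacetophenone
Conditions: 2-methylbut-2-ene (excess), Grubbs II (3 mol %), CH2Cl2, 40 °C, sealed tube
Reagents that add atoms: 2-methylbut-2-ene CC=C(C)C
Why: Olefin cross-metathesis turns the terminal allyl into prenyl, is driven by loss of propene, and tolerates the ketone, the chelated phenol and the MOM group.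

Step 5
Reactants: 7 2,4-dihydroxybenzaldehyde
Product: 8 2,4-bis(methoxymethoxy)benzaldehyde
Conditions: NaH (2.4 equiv), MOMCl (2.4 equiv), DMF, 0 °C to rt
Reagents that add atoms: chloromethyl methyl ether COCCl
Why: Exhaustive O-alkylation of the bis-phenoxide, with NaH overcoming the chelation of the 2-OH.

Step 6
Reactants: 6 2-hydroxy-4-(methoxymethoxy)-3-prenylacetophenone; 8 2,4-bis(methoxymethoxy)benzaldehyde
Product: 10 (E)-3-[2,4-bis(MOMO)phenyl]-1-[2-hydroxy-4-(MOMO)-3-prenylphenyl]prop-2-en-1-one (tri-O-MOM morachalcone A), via aldol adduct 9 (not isolated)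
Conditions: KOH (10 equiv), EtOH, rt, 36 h; neutralise to pH 6 at 0 °C
Reagents that add atoms: none
Why: Claisen–Schmidt crossed aldol condensation between the only enolisable ketone and a non-enolisable aldehyde, in which E1cB loss of water gives the conjugated E-enone and MOM ethers are base-stable.

Step 7
Reactants: 11 5-bromo-2-hydroxybenzaldehyde
Product: 12 5-bromo-2-(methoxymethoxy)benzaldehyde
Conditions: NaH (1.2 equiv), MOMCl (1.2 equiv), DMF, 0 °C to rt
Reagents that add atoms: chloromethyl methyl ether COCCl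
Why: O-alkylation of the phenoxide masks the phenol that later becomes the B-ring 2'-OH.

Step 8
Reactants: 13 2-methylbut-1-en-3-yne
Product: 14 (E)-4,4,5,5-tetramethyl-2-(3-methylbuta-1,3-dien-1-yl)-1,3,2-dioxaborolane
Conditions: pinacolborane, Cp2ZrHCl (5 mol %), Et3N (10 mol %), neat, 60 °C
Reagents that add atoms: pinacolborane [H]B1OC(C)(C)C(C)(C)O1
Why: Zirconium-catalysed syn-hydroboration of the terminal alkyne puts boron on the terminal carbon with E geometry and leaves the 1,1-disubstituted alkene alone.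

Step 9
Reactants: 12 5-bromo-2-(methoxymethoxy)benzaldehyde; 14 (E)-dienyl pinacol boronate
Product: 15 2-(methoxymethoxy)-5-[(1E)-3-methylbuta-1,3-dien-1-yl]benzaldehyde
Conditions: Pd(dppf)Cl2 (3 mol %), K2CO3, dioxane/H2O 4:1, 80 °C
Reagents that add atoms: none
Why: Suzuki–Miyaura coupling proceeds with retention of the E-alkenyl geometry and tolerates the aldehyde and the MOM group.

Step 10
Reactants: 10 tri-O-MOM morachalcone A; 15 2-(methoxymethoxy)-5-[(1E)-3-methylbuta-1,3-dien-1-yl]benzaldehyde (2 equiv)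
Product: 18 5-{(1R,5S,6R)-5-[2,4-bis(MOMO)phenyl]-6-[2-hydroxy-4-(MOMO)-3-prenylbenzoyl]-3-methylcyclohex-2-en-1-yl}-2-(methoxymethoxy)benzaldehyde (all-trans exo adduct), via chalcone VANOL borate 16 (not isolated), via adduct VANOL borate 17 (not isolated)
Conditions: (S)-VANOL (1.2 equiv), BH3·THF (1.2 equiv), AcOH (1.2 equiv), THF, rt; then 10, rt, evaporate; then 15, 5 Å MS, THF, rt to 40 °C, 48 h; aqueous work-up, chromatography (VANOL recovered)
Reagents that add atoms: none
Why: In this chiral boron-promoted Diels–Alder reaction of the chelated 2'-hydroxychalcone, the diene CH2 terminus bonds to the chalcone β-carbon (regiochemistry), the E-enone sets C5/C6 trans, the exo approach sets C1/C6 trans, the VANOL pocket shields one enone face to set (1R,5S,6R), all B–H is consumed before aldehyde 15 is added, and the endo isomer is removed by chromatography.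

Step 11
Reactants: 18 all-trans exo adduct aldehyde
Product: 19 5-(core)-2-(methoxymethoxy)benzaldehyde
Conditions: NaH (1.3 equiv), MOMCl (1.5 equiv), DMF, 0 °C
Reagents that add atoms: chloromethyl methyl ether COCCl
Why: O-alkylation of the hindered chelated phenoxide removes the free o-hydroxyaryl ketone, which would undergo Dakin-type oxidation in step 15, and the only epimerisable centre (C6) already has the favoured all-equatorial arrangement.

Step 12
Reactants: 1 2,4-dihydroxyacetophenone
Product: 20 2-hydroxy-4-(methoxymethoxy)acetophenone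
Conditions: MOMCl (1.1 equiv), K2CO3, acetone, rt
Reagents that add atoms: chloromethyl methyl ether COCCl
Why: Selective O-alkylation of the non-chelated 4-OH.

Step 13
Reactants: 20 2-hydroxy-4-(methoxymethoxy)acetophenone
Product: 21 2-(allyloxy)-4-(methoxymethoxy)acetophenone
Conditions: allyl bromide (1.5 equiv), K2CO3, DMF, 60 °C
Reagents that add atoms: allyl bromide C=CCBr
Why: Williamson etherification under forcing conditions puts an allyl group, orthogonal to MOM, on the oxygen that must later be released alone to close the pyranone ring.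

Step 14 (key fragment union)
Reactants: 19 5-(core)-2-(methoxymethoxy)benzaldehyde; 21 2-(allyloxy)-4-(methoxymethoxy)acetophenone (1.3 equiv)
Product: 23 (E)-1-[2-(allyloxy)-4-(MOMO)phenyl]-3-[5-(core)-2-(MOMO)phenyl]prop-2-en-1-one, via aldol adduct 22 (not isolated)
Conditions: KOH (10 equiv), EtOH/THF 2:1, rt, 36 h
Reagents that add atoms: none
Why: In this intermolecular Claisen–Schmidt aldol condensation the methyl ketone enolate adds to the only aldehyde, E1cB dehydration gives the E-enone, addition to the hindered tertiary α-carbon of the core ketone is reversible and cannot dehydrate, and the all-trans core is the thermodynamic epimer so it is not scrambled.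

Step 15
Reactants: 23 (E)-enone
Product: 24 [2-(allyloxy)-4-(MOMO)phenyl]{(2R,3S)-3-[5-(core)-2-(MOMO)phenyl]oxiran-2-yl}methanone
Conditions: poly-L-leucine, urea·H2O2 (1.5 equiv), DBU (1.5 equiv), THF, rt
Reagents that add atoms: urea–hydrogen peroxide NC(N)=O.OO
Why: In this Juliá–Colonna (Weitz–Scheffer type) nucleophilic epoxidation the hydroperoxide attacks only the electron-poor enone (the prenyl, allyl and ring alkenes are inert), the poly-L-leucine helix delivers the trans-(αR,βS)-epoxide, and the minor diastereomer is removed by chromatography.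

Step 16
Reactants: 24 (2R,3S)-epoxy ketone
Product: 26 (2R,3R)-2-[5-(core)-2-(MOMO)phenyl]-3-hydroxy-7-(methoxymethoxy)chroman-4-one, via phenol epoxide 25 (not isolated)
Conditions: Pd(PPh3)4 (5 mol %), morpholine (3 equiv), THF, rt, Ar
Reagents that add atoms: none
Why: Tsuji–Trost deallylation frees only the 2'-phenol, which opens the epoxide at the benzylic carbon by 6-endo SN2 attack with inversion (βS to 2R) while the Cα–O bond is untouched (αR to 3R), giving the 2,3-trans ring, and the still-masked B-ring oxygen cannot compete.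

Step 17
Reactants: 26 hexa-O-MOM dihydroflavonol
Product: 27 (2R,3R)-2-{5-[(1R,5S,6R)-5-(2,4-dihydroxyphenyl)-6-(2,4-dihydroxy-3-prenylbenzoyl)-3-methylcyclohex-2-en-1-yl]-2-hydroxyphenyl}-3,7-dihydroxychroman-4-one (target)
Conditions: 3 M aq HCl, MeOH/THF, 45 °C, 2–4 h
Reagents that add atoms: none
Why: Acid-catalysed transacetalisation cleaves all six aryl MOM ethers under conditions routinely survived by o-prenylphenols and dihydroflavonols, and the 2,3-trans and all-trans ring arrangements are the thermodynamic ones so no stereocentre is lost.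

## Compound list
1 | 2,4-dihydroxyacetophenone | CC(=O)c1ccc(O)cc1O | starting material
2 | 4-(allyloxy)-2-hydroxyacetophenone | CC(=O)c1ccc(OCC=C)cc1O | intermediate
3 | 4-acetyl-3-hydroxy-2-(prop-2-en-1-yl)cyclohexa-3,5-dien-1-one (not isolated) | CC(=O)C1=C(O)C(CC=C)C(=O)C=C1 | intermediate
4 | 3-allyl-2,4-dihydroxyacetophenone | CC(=O)c1ccc(O)c(CC=C)c1O | intermediate
5 | 3-allyl-2-hydroxy-4-(methoxymethoxy)acetophenone | CC(=O)c1ccc(OCOC)c(CC=C)c1O | intermediate
6 | 2-hydroxy-4-(methoxymethoxy)-3-prenylacetophenone | CC(=O)c1ccc(OCOC)c(CC=C(C)C)c1O | intermediate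
7 | 2,4-dihydroxybenzaldehyde | O=Cc1ccc(O)cc1O | starting material
8 | 2,4-bis(methoxymethoxy)benzaldehyde | O=Cc1ccc(OCOC)cc1OCOC | intermediate
9 | 3-[2,4-bis(MOMO)phenyl]-3-hydroxy-1-[2-hydroxy-4-(MOMO)-3-prenylphenyl]propan-1-one (not isolated) | CC(C)=CCc1c(OCOC)ccc(C(=O)CC(O)c2ccc(OCOC)cc2OCOC)c1O | intermediate
10 | tri-O-MOM morachalcone A, E | CC(C)=CCc1c(OCOC)ccc(C(=O)/C=C/c2ccc(OCOC)cc2OCOC)c1O | intermediate
11 | 5-bromo-2-hydroxybenzaldehyde | O=Cc1cc(Br)ccc1O | starting material
12 | 5-bromo-2-(methoxymethoxy)benzaldehyde | O=Cc1cc(Br)ccc1OCOC | intermediate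
13 | 2-methylbut-1-en-3-yne | C=C(C)C#C | starting material
14 | (E)-4,4,5,5-tetramethyl-2-(3-methylbuta-1,3-dien-1-yl)-1,3,2-dioxaborolane | C=C(C)/C=C/B1OC(C)(C)C(C)(C)O1 | intermediate
15 | 2-(methoxymethoxy)-5-[(1E)-3-methylbuta-1,3-dien-1-yl]benzaldehyde | C=C(C)/C=C/c1ccc(OCOC)c(C=O)c1 | intermediate
16 | borate of 10 bound through its 2'-O to (S)-VANOL-boron (not isolated; axial chirality given in the name only) | CC(C)=CCc1c(OCOC)ccc(C(=O)/C=C/c2ccc(OCOC)cc2OCOC)c1OB1Oc2c(c(-c3ccccc3)cc3ccccc23)-c2c(O1)c3ccccc3cc2-c2ccccc2 | intermediate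
17 | (S)-VANOL borate of adduct 18 (not isolated) | CC(C)=CCc1c(OCOC)ccc(C(=O)[C@@H]2[C@@H](c3ccc(OCOC)cc3OCOC)CC(C)=C[C@H]2c2ccc(OCOC)c(C=O)c2)c1OB1Oc2c(c(-c3ccccc3)cc3ccccc23)-c2c(O1)c3ccccc3cc2-c2ccccc2 | intermediate
18 | (1R,5S,6R) all-trans exo adduct aldehyde with free 2-OH on the aroyl ring | CC(C)=CCc1c(OCOC)ccc(C(=O)[C@@H]2[C@@H](c3ccc(OCOC)cc3OCOC)CC(C)=C[C@H]2c2ccc(OCOC)c(C=O)c2)c1O | intermediate
19 | 5-(core)-2-(methoxymethoxy)benzaldehyde | CC(C)=CCc1c(OCOC)ccc(C(=O)[C@@H]2[C@@H](c3ccc(OCOC)cc3OCOC)CC(C)=C[C@H]2c2ccc(OCOC)c(C=O)c2)c1OCOC | intermediate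
20 | 2-hydroxy-4-(methoxymethoxy)acetophenone | CC(=O)c1ccc(OCOC)cc1O | intermediate
21 | 2-(allyloxy)-4-(methoxymethoxy)acetophenone | CC(=O)c1ccc(OCOC)cc1OCC=C | intermediate
22 | 1-[2-(allyloxy)-4-(MOMO)phenyl]-3-[5-(core)-2-(MOMO)phenyl]-3-hydroxypropan-1-one, carbinol epimers (not isolated) | CC(C)=CCc1c(OCOC)ccc(C(=O)[C@@H]2[C@@H](c3ccc(OCOC)cc3OCOC)CC(C)=C[C@H]2c2ccc(OCOC)c(C(O)CC(=O)c3ccc(OCOC)cc3OCC=C)c2)c1OCOC | intermediate
23 | (E)-1-[2-(allyloxy)-4-(MOMO)phenyl]-3-[5-(core)-2-(MOMO)phenyl]prop-2-en-1-one | CC(C)=CCc1c(OCOC)ccc(C(=O)[C@@H]2[C@@H](c3ccc(OCOC)cc3OCOC)CC(C)=C[C@H]2c2ccc(OCOC)c(/C=C/C(=O)c3ccc(OCOC)cc3OCC=C)c2)c1OCOC | intermediate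
24 | [2-(allyloxy)-4-(MOMO)phenyl]{(2R,3S)-3-[5-(core)-2-(MOMO)phenyl]oxiran-2-yl}methanone | CC(C)=CCc1c(OCOC)ccc(C(=O)[C@@H]2[C@@H](c3ccc(OCOC)cc3OCOC)CC(C)=C[C@H]2c2ccc(OCOC)c([C@@H]3O[C@H]3C(=O)c4ccc(OCOC)cc4OCC=C)c2)c1OCOC | intermediate
25 | [2-hydroxy-4-(MOMO)phenyl]{(2R,3S)-3-[5-(core)-2-(MOMO)phenyl]oxiran-2-yl}methanone (not isolated) | CC(C)=CCc1c(OCOC)ccc(C(=O)[C@@H]2[C@@H](c3ccc(OCOC)cc3OCOC)CC(C)=C[C@H]2c2ccc(OCOC)c([C@@H]3O[C@H]3C(=O)c4ccc(OCOC)cc4O)c2)c1OCOC | intermediate
26 | (2R,3R)-2-[5-(core)-2-(MOMO)phenyl]-3-hydroxy-7-(methoxymethoxy)chroman-4-one | CC(C)=CCc1c(OCOC)ccc(C(=O)[C@@H]2[C@@H](c3ccc(OCOC)cc3OCOC)CC(C)=C[C@H]2c2ccc(OCOC)c([C@H]3Oc4cc(OCOC)ccc4C(=O)[C@@H]3O)c2)c1OCOC | intermediate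
27 | CNP0268637.1 | CC(C)=CCc1c(O)ccc(C(=O)[C@@H]2[C@@H](c3ccc(O)cc3O)CC(C)=C[C@H]2c2ccc(O)c([C@H]3Oc4cc(O)ccc4C(=O)[C@@H]3O)c2)c1O | target

## Count and risks
Total steps: 17. Longest linear sequence: 11 steps (1, 2, 3, 4, 6, 10, 11, 14, 15, 16, 17).

**Step 10 (exo/endo ratio, rate with the electron-rich MOM chalcone, sense of induction).** The fallback sets out from 10 and 15 and comes back at 18. Reagent control is given up. The cycloaddition is run without a chiral ligand on silica-supported silver nanoparticles (CH2Cl2, 50 °C). The all-trans adduct is isolated by chromatography as the racemate, that is 18 together with the mirror-image adduct ent-18 F1. The two are separated by preparative SFC on an amylose-type chiral phase, and 18 then enters step 11 unchanged.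

**Step 15 (a large, ortho-alkoxy-substituted enone may be slow or poorly selective on the polypeptide).** The fallback sets out from 21 and 19 and comes back at 24, bypassing enone 23 and peroxide chemistry. Ketone 21 is chlorinated through its lithium enolate (LiHMDS, THF, −78 °C, then NCS) to give 2-chloro-1-[2-(allyloxy)-4-(methoxymethoxy)phenyl]ethan-1-one F2. F2 is then joined to aldehyde 19 in an asymmetric Darzens condensation (cinchona-derived quaternary ammonium phase-transfer catalyst, LiOH, CH2Cl2, 0 °C). Aldol addition followed by ring closure gives the trans-epoxy ketone directly. The pseudoenantiomeric catalyst that favours (2R,3S) is chosen. Because the core is enantiopure, the other epoxide is a diastereomer and is separable on silica.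

**Step 17 (six acid cleavages next to an o-prenylresorcinol and an ionisable C2).** The fallback sets out from 26 and comes back at 27. The acetals are first exchanged for silyl ethers under non-acidic conditions (TESOTf, 2,2'-bipyridyl, MeCN, 0 °C to rt, aqueous quench). This also silylates the 3-OH and gives the isolable heptakis(triethylsilyl) ether of the target F3. F3 is then desilylated with Et3N·3HF in THF at 0 °C, so the free polyphenol never meets mineral acid.

## Further compounds
F1 | step 10 | ent-18, (1S,5R,6S) all-trans adduct aldehyde | CC(C)=CCc1c(OCOC)ccc(C(=O)[C@H]2[C@H](c3ccc(OCOC)cc3OCOC)CC(C)=C[C@@H]2c2ccc(OCOC)c(C=O)c2)c1O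
F2 | step 15 | 2-chloro-1-[2-(allyloxy)-4-(methoxymethoxy)phenyl]ethan-1-one | C=CCOc1cc(OCOC)ccc1C(=O)CCl
F3 | step 17 | heptakis(triethylsilyl) ether of 27 | CC(C)=CCc1c(O[Si](CC)(CC)CC)ccc(C(=O)[C@@H]2[C@@H](c3ccc(O[Si](CC)(CC)CC)cc3O[Si](CC)(CC)CC)CC(C)=C[C@H]2c2ccc(O[Si](CC)(CC)CC)c([C@H]3Oc4cc(O[Si](CC)(CC)CC)ccc4C(=O)[C@@H]3O[Si](CC)(CC)CC)c2)c1O[Si](CC)(CC)CC
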